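**Retrosynthetic overview**

1. Feature: in ring A the diaryl ketone carbon (C7, on C1) and the formyl carbon (C8, on C2) sit on neighbouring ring atoms. C7–C8 is treated as one two-carbon unit fused across C1–C2 as a cyclobutene and cut between C7 and C8 at the end.
2. Last disconnection: the C7–C8 bond of a benzocyclobutene-1,2-diol (glycol cleavage gives ketone and aldehyde together), followed by removal of four MOM ethers.
3. C7–C1′: the ring B aryllithium (from orcinol) adds to the benzocyclobutenedione at the carbonyl on C1, the one not conjugated with the C3 and C5 oxygens.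
4. C1–C7 and C2–C8: [2+2] cycloaddition of the ring A aryne (C1≡C2) with the ketene silyl acetal of a silyloxyacetate. The aryne precursor comes from phloroglucinol by two carbamate-directed ortho-metalations in one flask on a single N-silylation (silicon first, then prenyl).
5. Ring order: rings A and B are bought as phloroglucinol and orcinol. The only ring formed is the cyclobutene (step 7), opened again in step 14.

Key step: step 7

Remark: ring A is numbered as in the target throughout (C1 carries C7, C2 carries C8, C3 and C5 carry oxygen, C4 is CH, C6 carries the prenyl group); C1′ is the ring B carbon bonded to C7. The target is achiral; the stereocentres of 19, 20, 26 and 27 are formed without control and are all destroyed before the end.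

**Route**

Step 1
Reactants: 1 phloroglucinol
Product: 2 3,5-bis(methoxymethoxy)phenol
Conditions: MOMCl (2 equiv), i-Pr2NEt, DMF, 0 °C → rt
Reagents that add atoms: chloromethyl methyl ether, COCCl
Why: O-alkylation of the phenol with the reactive α-chloro ether (Williamson type); with two equivalents the bis-ether should be the main component of a statistical mixture, separable by chromatography, with the mono-ether recycled.

Step 2
Reactants: 2 3,5-bis(methoxymethoxy)phenol
Product: 3 3,5-bis(methoxymethoxy)phenyl N-isopropylcarbamate
Conditions: i-PrNCO, Et3N (cat.), CH2Cl2, rt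
Reagents that add atoms: isopropyl isocyanate, CC(C)N=C=O
Why: Base-catalysed addition of the phenol to the isocyanate gives the N–H carbamate, a strong ortho-directing group that can later be removed by a mild E1cB path even when flanked by two ortho substituents.

Step 3
Reactants: 3 3,5-bis(methoxymethoxy)phenyl N-isopropylcarbamate; 4 prenyl bromide
Product: 11 3,5-bis(methoxymethoxy)-2-(3-methylbut-2-en-1-yl)-6-(trimethylsilyl)phenyl N-isopropylcarbamate, via N-silyl carbamate 5 (not isolated), via aryllithium 6 (not isolated), via disilyl carbamate 7 (not isolated), via silylated aryllithium 8 (not isolated), via arylcopper 9 (not isolated), via N-silyl prenyl carbamate 10 (not isolated)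
Conditions: TMSOTf, TMEDA, Et2O, 0 °C → rt; s-BuLi (2 equiv), TMEDA, −78 °C; TMSCl (1.0 equiv), −78 → 0 °C; s-BuLi (1.2 equiv), −78 °C; CuBr·SMe2, THF, −78 °C; 4, −78 → 0 °C; aq NH4Cl
Reagents that add atoms: chlorotrimethylsilane, C[Si](C)(C)Cl
Why: Sequential directed ortho-metalation in one flask, in which the N–H is masked once as the N-silyl carbamate (the silyl triflate is consumed at once as its TMEDA complex, sparing the aryl acetals, and one equivalent of s-BuLi is taken up by the ammonium triflate) and this N–Si bond is kept through both metalations: the first lithiation takes C2 between the carbamate and a MOM ether and is trapped by one equivalent of TMSCl, the second should take C6, the remaining position between the carbamate and a MOM ether, rather than C4 between the two weaker directors, the derived arylcopper is alkylated by prenyl bromide at its primary carbon (SN2) while copper suppresses the anionic ortho-Fries shift, and the N–Si bond is hydrolysed only on the final work-up; placing silicon before the prenyl group keeps a benzylic-allylic CH2 away from the strong base.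

Step 4
Reactants: 11 3,5-bis(methoxymethoxy)-2-(3-methylbut-2-en-1-yl)-6-(trimethylsilyl)phenyl N-isopropylcarbamate
Product: 13 3,5-bis(methoxymethoxy)-2-(3-methylbut-2-en-1-yl)-6-(trimethylsilyl)phenyl trifluoromethanesulfonate, via phenol 12 (not isolated)
Conditions: DBU, Et2NH (1.1 equiv), MeCN, 40 °C; then PhNTf2, rt
Reagents that add atoms: N-phenylbis(trifluoromethanesulfonimide), O=S(=O)(N(c1ccccc1)S(=O)(=O)C(F)(F)F)C(F)(F)F
Why: E1cB cleavage of the secondary carbamate (DBU removes the N–H proton, isopropyl isocyanate is expelled and trapped by the small excess of Et2NH) frees the hindered phenoxide without touching acetal, alkene or aryl–silicon groups, and triflyl transfer in the same flask gives the ortho-silylaryl triflate.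

Step 5
Reactants: 14 methyl glycolate
Product: 15 methyl 2-(tert-butyldimethylsilyloxy)acetate
Conditions: TBSCl, imidazole, CH2Cl2, rt
Reagents that add atoms: tert-butyldimethylsilyl chloride, CC(C)(C)[Si](C)(C)Cl
Why: Standard imidazole-promoted silylation of a primary alcohol.

Step 6
Reactants: 15 methyl 2-(tert-butyldimethylsilyloxy)acetate
Product: 17 1-methoxy-1,2-bis(tert-butyldimethylsilyloxy)ethene, via lithium enolate 16 (not isolated)
Conditions: LiN(i-Pr)2, TBSCl, THF, −78 °C; DMPU, −78 °C → rt
Reagents that add atoms: tert-butyldimethylsilyl chloride, CC(C)(C)[Si](C)(C)Cl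
Why: Ester enolisation and O-silylation of the enolate gives the ketene silyl acetal; the chlorosilane is present during enolisation so that the α-silyloxy enolate is trapped before silyl migration, and the double-bond geometry is immaterial for step 7.

Step 7
Reactants: 13 3,5-bis(methoxymethoxy)-2-(3-methylbut-2-en-1-yl)-6-(trimethylsilyl)phenyl trifluoromethanesulfonate; 17 1-methoxy-1,2-bis(tert-butyldimethylsilyloxy)ethene
Product: 19 7,8-bis(tert-butyldimethylsilyloxy)-8-methoxy-3,5-bis(methoxymethoxy)-6-prenyl-7,8-dihydrobenzocyclobutene (diastereomer mixture), via aryne 18 (not isolated)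
Conditions: CsF (3 equiv), 17 (3 equiv), MeCN, 0 °C → rt
Reagents that add atoms: none
Why: Fluoride attacks the aryl silicon of 13 and triflate leaves from the neighbouring carbon, giving aryne 18 with the strained bond between C1 and C2 of ring A. The electron-rich CH(OTBS) carbon of 17 adds to C1, the aryne carbon remote from the C3 oxygen, so that the aryl anion develops at C2 next to that inductively withdrawing oxygen, and this anion then captures the silyloxy(methoxy)carbenium carbon. This second bond closes the four-membered ring by anion–cation collapse (4-exo attack on the C=O+ bond), so the process is a stepwise polar [2+2] cycloaddition, the known reaction of alkoxyarynes with ketene silyl acetals that gives benzocyclobutenone acetals. The two new stereocentres at C7 and C8 are not controlled and need not be, since C8 becomes a carbonyl in step 8 and C7 in step 9. The step needs chemoselectivity only: the ketene acetal, used in excess and far more nucleophilic than the prenyl alkene, must intercept the aryne before it oligomerises, and its bulky tert-butyldimethylsilyl groups slow fluoride attack at its own silicon. Regiochemistry is not required because C7 and C8 both end as carbonyl carbons, although the C3 oxygen should give the isomer drawn.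

Step 8
Reactants: 19 7,8-bis(tert-butyldimethylsilyloxy)-8-methoxy-3,5-bis(methoxymethoxy)-6-prenyl-7,8-dihydrobenzocyclobutene
Product: 20 7-hydroxy-3,5-bis(methoxymethoxy)-6-prenylbenzocyclobuten-8-one (racemic)
Conditions: HF·pyridine, pyridine, THF, 0 °C → rt
Reagents that add atoms: none
Why: Fluoride-mediated desilylation cleaves both Si–O bonds; the hemiketal at C8 collapses to the ketone with loss of methanol and C7 is left as the secondary alcohol, the pyridine buffer keeping the aryl MOM ethers intact; the C7 stereocentre is racemic and is erased in step 9.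

Step 9
Reactants: 20 7-hydroxy-3,5-bis(methoxymethoxy)-6-prenylbenzocyclobuten-8-one
Product: 21 3,5-bis(methoxymethoxy)-6-prenylbenzocyclobutene-7,8-dione
Conditions: Dess–Martin periodinane, pyridine, CH2Cl2, 0 °C → rt
Reagents that add atoms: none
Why: Dess–Martin oxidation of the α-hydroxy ketone to the 1,2-dione under buffered, non-basic conditions, which avoids base-induced opening of the strained hydroxy ketone.

Step 10
Reactants: 22 orcinol
Product: 23 4-chloro-5-methylbenzene-1,3-diol
Conditions: SO2Cl2 (1 equiv), Et2O, 0 °C → rt
Reagents that add atoms: sulfuryl chloride, O=S(=O)(Cl)Cl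
Why: Electrophilic aromatic chlorination, expected at C4 (ortho to one hydroxyl, para to the other) in preference to the more hindered C2 between the two hydroxyls, with one equivalent limiting dichlorination.

Step 11
Reactants: 23 4-chloro-5-methylbenzene-1,3-diol
Product: 24 2-chloro-1,5-bis(methoxymethoxy)-3-methylbenzene
Conditions: MOMCl, i-Pr2NEt, CH2Cl2, 0 °C → rt
Reagents that add atoms: chloromethyl methyl ether, COCCl
Why: O-Alkylation of both phenols installs the acetal groups that direct the lithiation in step 12.

Step 12
Reactants: 24 2-chloro-1,5-bis(methoxymethoxy)-3-methylbenzene; 21 3,5-bis(methoxymethoxy)-6-prenylbenzocyclobutene-7,8-dione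
Product: 26 7-aryl-7-hydroxy-3,5-bis(methoxymethoxy)-6-prenylbenzocyclobuten-8-one (aryl = 3-chloro-2,6-bis(methoxymethoxy)-4-methylphenyl; racemic), via aryllithium 25 (not isolated)
Conditions: 24, n-BuLi, THF, 0 °C; added to 21, THF, −78 °C; AcOH, −78 °C
Reagents that add atoms: none
Why: Directed ortho-metalation of 24 between its two MOM ethers (no hydrogen stands ortho to chlorine) gives 25, which undergoes 1,2-addition to the more electrophilic carbonyl of 21: C7 on C1 is meta to both ring oxygens, whereas C8 on C2 is ortho to the C3 oxygen and para to the C5 oxygen and is deactivated as a vinylogous carbonate; the C7 stereocentre forms as the racemate and is destroyed in step 14, and the cold acidic quench prevents ring opening of the alkoxide.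

Step 13
Reactants: 26 7-aryl-7-hydroxy-3,5-bis(methoxymethoxy)-6-prenylbenzocyclobuten-8-one
Product: 27 7-aryl-3,5-bis(methoxymethoxy)-6-prenyl-7,8-dihydrobenzocyclobutene-7,8-diol (diastereomer mixture)
Conditions: NaBH4, MeOH/THF, −20 → 0 °C
Reagents that add atoms: none
Why: Hydride reduction of the strained cyclobutenone carbonyl; attack anti to the bulky C7 aryl group should give mainly the trans-diol, but the configuration at C8 is irrelevant because both carbinol centres are destroyed in step 14.

Step 14
Reactants: 27 7-aryl-3,5-bis(methoxymethoxy)-6-prenyl-7,8-dihydrobenzocyclobutene-7,8-diol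
Product: 28 2-[3-chloro-2,6-bis(methoxymethoxy)-4-methylbenzoyl]-4,6-bis(methoxymethoxy)-3-prenylbenzaldehyde
Conditions: Pb(OAc)4, CH2Cl2, 0 °C
Reagents that add atoms: none
Why: Criegee glycol cleavage: Pb(OAc)4 is chosen over periodate because it also cleaves trans-diols that cannot form a cyclic ester, and rupture of the doubly benzylic C7–C8 bond is helped by release of four-ring strain, giving the diaryl ketone and the aldehyde together at the correct oxidation level without passing a lactol or phthalide stage.

Step 15
Reactants: 28 2-[3-chloro-2,6-bis(methoxymethoxy)-4-methylbenzoyl]-4,6-bis(methoxymethoxy)-3-prenylbenzaldehyde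
Product: 29 Pestalone E
Conditions: HCl (aq)/MeOH, rt
Reagents that add atoms: none
Why: Acid-catalysed acetal exchange with methanol removes the four aryl MOM groups; dilute acid at room temperature is used so that the C5 phenol does not add to the prenyl double bond, and any dimethyl acetal formed at the aldehyde reverts on aqueous work-up.

**Compound list**

1 | phloroglucinol | Oc1cc(O)cc(O)c1 | starting material
2 | 3,5-bis(methoxymethoxy)phenol | COCOc1cc(O)cc(OCOC)c1 | intermediate
3 | 3,5-bis(methoxymethoxy)phenyl N-isopropylcarbamate | CC(C)NC(=O)Oc1cc(OCOC)cc(OCOC)c1 | intermediate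
4 | prenyl bromide (1-bromo-3-methylbut-2-ene) | CC(C)=CCBr | starting material
5 | 3,5-bis(methoxymethoxy)phenyl N-isopropyl-N-(trimethylsilyl)carbamate | CC(C)N([Si](C)(C)C)C(=O)Oc1cc(OCOC)cc(OCOC)c1 | intermediate (not isolated)
6 | 2-lithio derivative of 5 | CC(C)N([Si](C)(C)C)C(=O)Oc1cc(OCOC)cc(OCOC)c1[Li] | intermediate (not isolated)
7 | 3,5-bis(methoxymethoxy)-2-(trimethylsilyl)phenyl N-isopropyl-N-(trimethylsilyl)carbamate | CC(C)N([Si](C)(C)C)C(=O)Oc1cc(OCOC)cc(OCOC)c1[Si](C)(C)C | intermediate (not isolated)
8 | 6-lithio derivative of 7 | CC(C)N([Si](C)(C)C)C(=O)Oc1c([Li])c(OCOC)cc(OCOC)c1[Si](C)(C)C | intermediate (not isolated)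
9 | arylcopper derived from 8 | CC(C)N([Si](C)(C)C)C(=O)Oc1c([Cu])c(OCOC)cc(OCOC)c1[Si](C)(C)C | intermediate (not isolated)
10 | 3,5-bis(methoxymethoxy)-2-prenyl-6-(trimethylsilyl)phenyl N-isopropyl-N-(trimethylsilyl)carbamate | CC(C)=CCc1c(OCOC)cc(OCOC)c([Si](C)(C)C)c1OC(=O)N(C(C)C)[Si](C)(C)C | intermediate (not isolated)
11 | 3,5-bis(methoxymethoxy)-2-(3-methylbut-2-en-1-yl)-6-(trimethylsilyl)phenyl N-isopropylcarbamate | CC(C)=CCc1c(OCOC)cc(OCOC)c([Si](C)(C)C)c1OC(=O)NC(C)C | intermediate
12 | 3,5-bis(methoxymethoxy)-2-(3-methylbut-2-en-1-yl)-6-(trimethylsilyl)phenol (present as its amidinium phenoxide) | CC(C)=CCc1c(OCOC)cc(OCOC)c([Si](C)(C)C)c1O | intermediate (not isolated)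
13 | 3,5-bis(methoxymethoxy)-2-(3-methylbut-2-en-1-yl)-6-(trimethylsilyl)phenyl trifluoromethanesulfonate | CC(C)=CCc1c(OCOC)cc(OCOC)c([Si](C)(C)C)c1OS(=O)(=O)C(F)(F)F | intermediate
14 | methyl glycolate | COC(=O)CO | starting material
15 | methyl 2-(tert-butyldimethylsilyloxy)acetate | COC(=O)CO[Si](C)(C)C(C)(C)C | intermediate
16 | lithium enolate of 15 (geometry not defined) | COC(O[Li])=CO[Si](C)(C)C(C)(C)C | intermediate (not isolated)
17 | 1-methoxy-1,2-bis(tert-butyldimethylsilyloxy)ethene (drawn as Z; an E/Z mixture serves equally) | CO/C(O[Si](C)(C)C(C)(C)C)=C/O[Si](C)(C)C(C)(C)C | intermediate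
18 | ring A aryne, 3,5-bis(methoxymethoxy)-6-prenyl-1,2-didehydrobenzene | CC(C)=CCC1=C(OCOC)C=C(OCOC)C#C1 | intermediate (not isolated)
19 | benzocyclobutene cycloadduct: C7 (on C1) bears H and OTBS, C8 (on C2) bears OMe and OTBS; racemic mixture of diastereomers | CC(C)=CCc1c(OCOC)cc(OCOC)c2c1C(O[Si](C)(C)C(C)(C)C)C2(OC)O[Si](C)(C)C(C)(C)C | intermediate
20 | 7-hydroxy-3,5-bis(methoxymethoxy)-6-prenylbenzocyclobuten-8-one (racemic) | CC(C)=CCc1c(OCOC)cc(OCOC)c2c1C(O)C2=O | intermediate
21 | 3,5-bis(methoxymethoxy)-6-prenylbenzocyclobutene-7,8-dione | CC(C)=CCc1c(OCOC)cc(OCOC)c2c1C(=O)C2=O | intermediate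
22 | orcinol | Cc1cc(O)cc(O)c1 | starting material
23 | 4-chloro-5-methylbenzene-1,3-diol | Cc1cc(O)cc(O)c1Cl | intermediate
24 | 2-chloro-1,5-bis(methoxymethoxy)-3-methylbenzene | Cc1cc(OCOC)cc(OCOC)c1Cl | intermediate
25 | 3-chloro-2,6-bis(methoxymethoxy)-4-methylphenyllithium | Cc1cc(OCOC)c([Li])c(OCOC)c1Cl | intermediate (not isolated)
26 | 7-[3-chloro-2,6-bis(methoxymethoxy)-4-methylphenyl]-7-hydroxy-3,5-bis(methoxymethoxy)-6-prenylbenzocyclobuten-8-one (racemic) | CC(C)=CCc1c(OCOC)cc(OCOC)c2c1C(O)(c1c(OCOC)cc(C)c(Cl)c1OCOC)C2=O | intermediate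
27 | 7-[3-chloro-2,6-bis(methoxymethoxy)-4-methylphenyl]-3,5-bis(methoxymethoxy)-6-prenyl-7,8-dihydrobenzocyclobutene-7,8-diol (racemic, mainly trans expected) | CC(C)=CCc1c(OCOC)cc(OCOC)c2c1C(O)(c1c(OCOC)cc(C)c(Cl)c1OCOC)C2O | intermediate
28 | 2-[3-chloro-2,6-bis(methoxymethoxy)-4-methylbenzoyl]-4,6-bis(methoxymethoxy)-3-prenylbenzaldehyde | CC(C)=CCc1c(OCOC)cc(OCOC)c(C=O)c1C(=O)c1c(OCOC)cc(C)c(Cl)c1OCOC | intermediate
29 | Pestalone E | CC(C)=CCc1c(O)cc(O)c(C=O)c1C(=O)c1c(O)cc(C)c(Cl)c1O | target

**Step count**

Total: 15 steps. Longest linear sequence: 11 steps (1–4, 7–9, 12–15).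

**Steps most likely to fail**

Step 7. Fluoride may strip the silyl groups from the ketene acetal faster than the aryne is released, or the crowded aryne may be consumed by oligomerisation before cycloaddition, so that little cycloadduct forms. The fallback generates the same aryne without fluoride, by iodine–lithium exchange. It sets out from 3 and reverses the order of the two ortho-metalations, with iodine in place of silicon. In-flask N-silylation, s-BuLi/TMEDA, CuBr·SMe2 and prenyl bromide 4 should give 3,5-bis(methoxymethoxy)-2-(3-methylbut-2-en-1-yl)phenyl N-isopropylcarbamate F1. A second ortho-lithiation under the same N-silylation, in which the doubly flanked C–H between the carbamate and a MOM ether should still be removed faster than the benzylic-allylic CH2 at −78 °C, quenched with I2 at −78 °C, should give 2-iodo-3,5-bis(methoxymethoxy)-6-(3-methylbut-2-en-1-yl)phenyl N-isopropylcarbamate F2. DBU/Et2NH followed by PhNTf2 should give 2-iodo-3,5-bis(methoxymethoxy)-6-(3-methylbut-2-en-1-yl)phenyl trifluoromethanesulfonate F3. Treatment of F3 with n-BuLi in THF at −78 °C in the presence of 17 effects iodine–lithium exchange and loss of LiOTf; aryne 18 is then trapped under conditions where the ketene acetal is stable, and the route is rejoined at 19.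

Step 12. Coordination of the aryllithium to the C3 acetal oxygen may steer it to C8, or steric hindrance at C7 (next to the prenyl group) may slow the addition and allow double addition, so that site selectivity is lost. The fallback fixes the site by construction, using the polarity of the cycloaddition, and replaces steps 12–14. It sets out from 20. Ketalisation of the C8 carbonyl (HC(OMe)3, MeOH, pyridinium p-toluenesulfonate) should give 7-hydroxy-8,8-dimethoxy-3,5-bis(methoxymethoxy)-6-prenyl-7,8-dihydrobenzocyclobutene F4. Dess–Martin oxidation should give 8,8-dimethoxy-3,5-bis(methoxymethoxy)-6-prenylbenzocyclobuten-7-one F5, in which C7 is the only carbonyl. Addition of 25 at −78 °C should give the tertiary alcohol 7-aryl-7-hydroxy-8,8-dimethoxy-3,5-bis(methoxymethoxy)-6-prenyl-7,8-dihydrobenzocyclobutene F6. Deprotonation with KN(SiMe3)2 in THF (0 °C → rt) triggers alkoxide-accelerated opening of the four-membered ring across C7–C8, and C-protonation on work-up should give 2-[3-chloro-2,6-bis(methoxymethoxy)-4-methylbenzoyl]-4,6-bis(methoxymethoxy)-3-prenylbenzaldehyde dimethyl acetal F7, without a change of oxidation level. Mild hydrolysis of the acetal (oxalic acid on wet silica) rejoins the route at 28.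

Step 15. The liberated C5 phenol may add to the prenyl double bond under Brønsted acid (chroman ring closure), or the hindered and chelated acetal groups may be cleaved incompletely. The fallback sets out from 28 and avoids any contact between free phenol, alkene and acid. TMSOTf with 2,2′-bipyridyl in CH2Cl2 (0 °C → rt) exchanges each aryl MOM ether for a trimethylsilyl ether under aprotic, amine-buffered conditions, which should give the tetrakis(trimethylsilyl) ether of Pestalone E F8. Neutral hydrolysis (H2O/MeOH, rt) then cleaves the aryl silyl ethers and arrives at 29.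

**Further compounds**

F1 | step 7 | 3,5-bis(methoxymethoxy)-2-(3-methylbut-2-en-1-yl)phenyl N-isopropylcarbamate | CC(C)=CCc1c(OCOC)cc(OCOC)cc1OC(=O)NC(C)C
F2 | step 7 | 2-iodo-3,5-bis(methoxymethoxy)-6-(3-methylbut-2-en-1-yl)phenyl N-isopropylcarbamate | CC(C)=CCc1c(OCOC)cc(OCOC)c(I)c1OC(=O)NC(C)C
F3 | step 7 | 2-iodo-3,5-bis(methoxymethoxy)-6-(3-methylbut-2-en-1-yl)phenyl trifluoromethanesulfonate | CC(C)=CCc1c(OCOC)cc(OCOC)c(I)c1OS(=O)(=O)C(F)(F)F
F4 | step 12 | 7-hydroxy-8,8-dimethoxy-3,5-bis(methoxymethoxy)-6-prenyl-7,8-dihydrobenzocyclobutene (racemic) | CC(C)=CCc1c(OCOC)cc(OCOC)c2c1C(O)C2(OC)OC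
F5 | step 12 | 8,8-dimethoxy-3,5-bis(methoxymethoxy)-6-prenylbenzocyclobuten-7-one | CC(C)=CCc1c(OCOC)cc(OCOC)c2c1C(=O)C2(OC)OC
F6 | step 12 | 7-[3-chloro-2,6-bis(methoxymethoxy)-4-methylphenyl]-7-hydroxy-8,8-dimethoxy-3,5-bis(methoxymethoxy)-6-prenyl-7,8-dihydrobenzocyclobutene (racemic) | CC(C)=CCc1c(OCOC)cc(OCOC)c2c1C(O)(c1c(OCOC)cc(C)c(Cl)c1OCOC)C2(OC)OC
F7 | step 12 | 2-[3-chloro-2,6-bis(methoxymethoxy)-4-methylbenzoyl]-4,6-bis(methoxymethoxy)-3-prenylbenzaldehyde dimethyl acetal | CC(C)=CCc1c(OCOC)cc(OCOC)c(C(OC)OC)c1C(=O)c1c(OCOC)cc(C)c(Cl)c1OCOC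
F8 | step 15 | tetrakis(trimethylsilyl) ether of Pestalone E | CC(C)=CCc1c(O[Si](C)(C)C)cc(O[Si](C)(C)C)c(C=O)c1C(=O)c1c(O[Si](C)(C)C)cc(C)c(Cl)c1O[Si](C)(C)C
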